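Leave the solid base alone.

electrophile 0.020 M; nucleophile 1.05 equiv; solid base 3.00 equiv; time 15 s

    electrophile + nucleophile → acid set free + product (k1 = 2.11 L mol⁻¹ s⁻¹)
    nucleophile + acid set free ⇌ protonated nucleophile, settled at all times (K2 = 17000 L mol⁻¹)
    acid set free + free base ⇌ salt of the base, settled at all times (K3 = 3.17 × 10⁶ L mol⁻¹)
    2 electrophile → homo dimer (k4 = 0.970 L mol⁻¹ s⁻¹)
    solid base ⇌ free base, rate k5*(cs5 - [free base]) while solid is left; crystals form when [free base] > cs5 (cs5 = 7.3 mM, k5 = 0.0153 s⁻¹)

- percent here means electrophile units held: one homo dimer counts as two
- for a step with 2 of a species take k times the square, and two of it per event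
- solid base is a solid; its amount is given per volume of the solution
- at the start none of the solid base is in solution
- run time (flask): 15 s

- part of the electrophile that has reacted at 15 s
- share of the unused nucleophile that is free and not bound as protonated nucleophile, at 15 s

The flask holds electrophile and nucleophile in solution over undissolved solid base, and the acid set free has two takers. Free base binds acid more strongly than the nucleophile does, but it enters solution no faster than the dissolution coefficient times the solubility, a ceiling of 0.112 mM s⁻¹. Coupling at the charged amounts sets acid free at 0.886 mM s⁻¹. The quotient of these two rates, 7.93, is the supply ratio, and the acid beyond the ceiling falls on the nucleophile.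

Coupling and dimerisation together remove electrophile at 1.66 mM s⁻¹ at the start, and coupling takes 53.3% of that. The charge divided by this rate gives a time, and the run time over it is 1.25. Taken as second-order decay, the reckoning here has 55.5% reacted at 15 s. With coupling's starting share held throughout, that makes an estimated 5.92 mM of acid, against at most 1.68 mM of base dissolved, hardly any of the solid charged. So 4.24 mM of protonated nucleophile is expected, and a free share of 71.9%. While solid is left, more solid base changes neither term of the ratio.

The forecast gives 56% (53% to 59%) and 70% (66% to 74%), a free share below the reckoning here, holding that “the roughly 6 mM of acid made by coupling mostly protonates the nucleophile”.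

The flask gives 56.2% reacted and 70.3% free. Its salt of the base stands at 0.00165 M at 15.0 s, beside the 1.68 mM that the ceiling allows. In the neighbour flask charged with 0.0080 M of electrophile, at the same equivalents, the supply ratio falls to 1.27, and the free share there is 97.5%.

The numbers stand for no real mixture.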